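Zeta's readings between 15.0 min and 20.0 min give a turnover of accumulated substrate of 0.0529 min⁻¹, and the question is what that constant becomes when multiplied by the dosing time.

common to all: substrate 0.079 M (fed, over 40 min)

| flask | free catalyst | temperature | remark | time |
|---|---|---|---|---|
| theta | 9.1 mM | −25 °C | run made earlier |  |
| zeta | 32 mM | −8 °C | run made earlier |  |
| violet | 40 mM |  | at 5 °C throughout | 40 min |
| green | 12 mM |  | at −20 °C until 8.0 min, from then on at 5 °C | 40 min |

- theta (time / min: target / %): 6.00: 0; 12.0: 0; 15.0: 0.7; 25.0: 3.3; 30.0: 4.6; 40.0: 8.0
- zeta (time / min: target / %): 1.50: 0; 3.00: 1.8; 4.00: 2.2; 6.00: 4.0; 8.00: 2.4; 15.0: 12.5; 20.0: 19.8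

(standard deviation of a reading: 1 percentage point)

1. the flask that ends with the higher amount of target, in percent of the substrate charged, or "neither" when 2 percentage points or less lies between them (violet / green / neither)
2. final target, as a percentage of the substrate charged, in violet
3. final target, as a percentage of the substrate charged, in green

- the numbers in the tables scatter with a standard deviation of 1 percentage point
- percentages count the whole charge, also what has not yet gone in

How is a constant read off a target curve? By balance in fractions of the charge: the substrate present is the fraction dosed minus the target, and the rise of target over that fraction is the pseudo-first-order constant. Theta, between 30.0 min and 40.0 min, gives 0.00419 min⁻¹.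

How firm is that? Rough: theta's rise is 3.4 percentage points, and each reading scatters by 1 point.

Theta reads zero at 12.0 min. Is that a lag? Not provably: its constant predicts 0.754% there, less than the scatter.

What carries over? Assuming first order in free catalyst, the two runs give a temperature slope of 4950 K, though catalyst and temperature moved together. The dosing number N, the pseudo-first-order constant times the dosing time, is then 6.33 for violet. With the constant held steady through the dosing, the fraction left at the end of dosing is one minus exp(−N), divided by N. At an N of 1, one over the constant equals the dosing time; that is the crossing.

Violet? By this reckoning it keeps 15.8% as substrate, so 84.2% is target.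

Green? Its N is 0.328 cold and 1.90 warm, so the change of temperature carries green across the crossing. Cold, I reckon it forms 0.655%. Then the substrate dosed so far decays while the feed continues, and I reckon 54.6%. Violet ends higher.

The forecast, holding that “consumption is first order in accumulated substrate”, says violet, 85% and 58%; its green stands 3.4 points above mine.

The flasks give violet ahead, with 85.2% in violet and 56.6% in green.

    substrate + free catalyst → catalyst intermediate A (k = 0.932 M⁻¹ min⁻¹, Ea = 36.0 kJ mol⁻¹)
    catalyst intermediate A ⇌ catalyst intermediate B (K = 3.96, k = 0.653 min⁻¹, Ea = 79.0 kJ mol⁻¹, ΔH = −30.0 kJ mol⁻¹)
    catalyst intermediate B → free catalyst + target (k = 1.21 min⁻¹, Ea = 70.0 kJ mol⁻¹)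
    (constants at −20 °C)

In violet, the half-life of substrate by its step with free catalyst is 4.0 min at 22.8 min, far shorter than the dosing time of 40 min. Read this way, N is 6.89, which leaves 14.5% by the expression, and violet holds 14.5% of substrate at 40.0 min. With 0.10 M of free catalyst, a neighbour flask of violet has N scaled to 17.2, which leaves 5.81%, and that neighbour holds 5.8%.

The runs were computed on assumed constants.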